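**Retrosynthetic overview**
- The last step builds ring C and ring A together. Disconnect O1–C8a, C8–C8a and C4a–C5 to give an acyclic (S)-carbinol carrying a bis(methylthio)enone (C2–C3–C4–C4a–C8a) and a bis(silyloxy)diene made from a 3-acyl-dihydrocoumarin (C5–C8 with both benzyl groups).
- The diene terminus C8 can only bond to the O-bearing carbon C8a, and the lactone carbonyl becomes C5. The 8-/6-benzyl pattern is therefore fixed by connectivity, and the lactone also masks the phenol of the C6 benzyl group.
- The dihydrocoumarin unit comes from 3-acetylcoumarin and 2-hydroxy-5-(2-hydroxybenzyl)benzaldehyde (aldol condensation, then hydrogenation). That aldehyde comes from salicylaldehyde and 2-hydroxybenzyl alcohol.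
- The (S)-carbinol (future C2) comes from benzaldehyde and the silyl dienol ether of 4,4-bis(methylthio)but-3-en-2-one by catalytic asymmetric Mukaiyama aldol.
- Ring order: no ring is made before the last step. There the dihydropyranone (ring C) closes first and the benzenoid ring A second, in one pot.

Assumption: 3-acetylcoumarin and 4,4-bis(methylsulfanyl)but-3-en-2-one are bought (each is one step from commodity chemicals). Atom labels C2 to C8a follow the flavanone numbering of the target.

**Step 1**
Reactants: 1 salicylaldehyde; 2 2-hydroxybenzyl alcohol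
Product: 3 2-hydroxy-5-(2-hydroxybenzyl)benzaldehyde
Conditions: 1 (10 equiv, neat), TsOH·H2O (5 mol%), 90 °C, slow addition of 2; excess 1 distilled off
Reagents that add atoms: none
Why: Acid-catalysed Friedel–Crafts hydroxybenzylation (o-quinone methide / 2-hydroxybenzyl cation from 2) of salicylaldehyde, which reacts para to its OH as in the acid-catalysed formation of 5,5'-methylenebis(salicylaldehyde); the large excess of 1 outcompetes self-condensation of 2, and no stereocentre is formed.

**Step 2**
Reactants: 4 3-acetylcoumarin; 3 2-hydroxy-5-(2-hydroxybenzyl)benzaldehyde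
Product: 5 3-[(2E)-3-[2-hydroxy-5-(2-hydroxybenzyl)phenyl]prop-2-enoyl]-2H-chromen-2-one
Conditions: piperidine (0.2 equiv), EtOH, reflux
Reagents that add atoms: none
Why: Claisen–Schmidt (aldol) condensation at the acetyl CH3 of 4, the only enolisable position and the standard route to 3-cinnamoylcoumarins; the conjugated E-alkene forms under thermodynamic control.

**Step 3**
Reactants: 5 3-[(2E)-3-[2-hydroxy-5-(2-hydroxybenzyl)phenyl]prop-2-enoyl]-2H-chromen-2-one
Product: 6 3-[3-[2-hydroxy-5-(2-hydroxybenzyl)phenyl]propanoyl]chroman-2-one (C3 of the lactone uncontrolled and enolisable)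
Conditions: H2 (1 atm), 10% Pd/C, EtOAc–THF, rt
Reagents that add atoms: none
Why: Heterogeneous catalytic hydrogenation saturates both electron-poor C=C bonds (the enone and the alkylidene-β-dicarbonyl C3=C4 of the coumarin) while ketone, lactone and phenols are inert; the new lactone C3 centre is enolisable and is erased in step 7.

**Step 4**
Reactants: 7 4,4-bis(methylsulfanyl)but-3-en-2-one
Product: 8 [4,4-bis(methylsulfanyl)buta-1,3-dien-2-yl]oxy(trimethyl)silane
Conditions: LDA (1.1 equiv, commercial solution), THF, −78 °C; TMSCl (1.2 equiv), −78 °C → rt; pentane, filtration, Kugelrohr distillation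
Reagents that add atoms: chlorotrimethylsilane, C[Si](C)(C)Cl
Why: Kinetic deprotonation at the methyl group (the only enolisable site) and O-silylation (silyl enol ether formation) give the 2-siloxydiene, the sulfur analogue of a Brassard/Danishefsky diene.

**Step 5**
Reactants: 8 [4,4-bis(methylsulfanyl)buta-1,3-dien-2-yl]oxy(trimethyl)silane; 9 benzaldehyde
Product: 10 (5S)-1,1-bis(methylsulfanyl)-5-phenyl-5-(trimethylsilyloxy)pent-1-en-3-one
Conditions: Ti(OiPr)4/(S)-BINOL (1:1, 10 mol%), 4 Å MS, Et2O, −20 °C; non-aqueous work-up through Et3N-deactivated silica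
Reagents that add atoms: none
Why: Ti(IV)–BINOL-catalysed enantioselective Mukaiyama aldol addition of the diene terminus to benzaldehyde (Keck-type, as used for Danishefsky- and Chan-type dienes); the (S)-BINOL complex directs Si-face attack, which sets the (5S)-carbinol that becomes C2 of the target, and silyl transfer delivers the O-TMS ether.

**Step 6**
Reactants: 6 3-[3-[2-hydroxy-5-(2-hydroxybenzyl)phenyl]propanoyl]chroman-2-one
Product: 11 2-(trimethylsilyloxy)-3-[1-(trimethylsilyloxy)-3-[2-(trimethylsilyloxy)-5-[2-(trimethylsilyloxy)benzyl]phenyl]prop-1-enyl]-4H-chromene (alkene geometry not controlled)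
Conditions: LDA (4.4 equiv, commercial solution), TMSCl (6 equiv, in situ quench), THF, −78 → 0 °C; pentane, filtration, evaporation; used at once
Reagents that add atoms: chlorotrimethylsilane, C[Si](C)(C)Cl
Why: Silylation of both phenols and double enolisation/O-silylation of the β-keto lactone (β-dicarbonyl enolate first, then γ-deprotonation on the ketone side) give the 1,3-bis(silyloxy)-1,3-diene (Chan-type diene formation); enolate formation also reopens any hemiketal between the phenol and the ketone, and the alkene geometry is immaterial.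

**Step 7**
Reactants: 10 (5S)-1,1-bis(methylsulfanyl)-5-phenyl-5-(trimethylsilyloxy)pent-1-en-3-one; 11 the tetrakis-TMS bis(silyloxy)diene
Product: 14 isouvarinol [(2S)-5,7-dihydroxy-6-(2-hydroxybenzyl)-8-[2-hydroxy-5-(2-hydroxybenzyl)benzyl]-2-phenylchroman-4-one], via (2S)-6-(methylsulfanyl)-2-phenyl-2,3-dihydropyran-4-one 12 (not isolated), via dihydropyranone keto-lactone 13 (not isolated)
Conditions: 10, TMSOTf (0.2 equiv), 2,6-di-tert-butyl-4-methylpyridine (0.3 equiv), CH2Cl2, −78 → −20 °C; add 11 (1.2 equiv), −78 → 0 °C; then MeOH, Et3N (3 equiv), 0 °C → rt, 2 h; AcOH quench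
Reagents that add atoms: none
Why: Proposed new method: catalytic TMSOTf ionises the bis(methylthio)enone of 10 to a dithio-stabilised siloxyallyl cation that is captured 6-endo by the silyl ether oxygen with loss of MeS–TMS (ring C = 12; the C2–O bond is never broken, so the S centre is carried over with retention; closest precedent: acid cyclisation of Mukaiyama-aldol adducts of Danishefsky/Brassard dienes to dihydropyranones); the 4-siloxy-6-(methylthio)pyrylium of 12 then takes the terminal carbon of the Chan-type diene 11 with loss of the second MeS group (vinylogous Mukaiyama–Michael addition–elimination, the first stage of the formal [3+3] cyclisations of 1,3-bis(silyloxy)dienes with β-thio- and β-alkoxy-enones, whose usual second stage is blocked here because C6 is fully substituted); methanolysis frees 13, whose C8–H is activated by C7=O and the vinylogous ester, and its dienolate attacks the aryl lactone through C4a (vinylogous Dieckmann, a polyketide-type Claisen aromatisation like the base-induced conversion of 6-acylmethyl-4-hydroxy-2-pyrones into acylphloroglucinols), releasing the phenol of the C6 benzyl group and tautomerising irreversibly to ring A; C8 is the diene terminus and must end next to the ether carbon C8a, so the two benzyl groups cannot exchange positions, and the transient sp3 centres of 13 are erased on aromatisation.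

**Compound list**
1 | salicylaldehyde (2-hydroxybenzaldehyde) | O=Cc1ccccc1O | starting material
2 | 2-hydroxybenzyl alcohol (saligenin) | OCc1ccccc1O | starting material
3 | 2-hydroxy-5-(2-hydroxybenzyl)benzaldehyde | O=Cc1cc(Cc2ccccc2O)ccc1O | intermediate
4 | 3-acetylcoumarin (3-acetyl-2H-chromen-2-one) | CC(=O)C1=Cc2ccccc2OC1=O | starting material
5 | 3-[(2E)-3-[2-hydroxy-5-(2-hydroxybenzyl)phenyl]prop-2-enoyl]-2H-chromen-2-one | O=C(/C=C/c1cc(Cc2ccccc2O)ccc1O)C1=Cc2ccccc2OC1=O | intermediate
6 | 3-[3-[2-hydroxy-5-(2-hydroxybenzyl)phenyl]propanoyl]chroman-2-one (lactone C3 uncontrolled, enolisable) | O=C(CCc1cc(Cc2ccccc2O)ccc1O)C1Cc2ccccc2OC1=O | intermediate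
7 | 4,4-bis(methylsulfanyl)but-3-en-2-one | CC(=O)C=C(SC)SC | starting material
8 | [4,4-bis(methylsulfanyl)buta-1,3-dien-2-yl]oxy(trimethyl)silane | C=C(O[Si](C)(C)C)C=C(SC)SC | intermediate
9 | benzaldehyde | O=Cc1ccccc1 | starting material
10 | (5S)-1,1-bis(methylsulfanyl)-5-phenyl-5-(trimethylsilyloxy)pent-1-en-3-one | CSC(SC)=CC(=O)C[C@H](O[Si](C)(C)C)c1ccccc1 | intermediate
11 | 2-(trimethylsilyloxy)-3-[1-(trimethylsilyloxy)-3-[2-(trimethylsilyloxy)-5-[2-(trimethylsilyloxy)benzyl]phenyl]prop-1-enyl]-4H-chromene (alkene geometry not controlled) | C[Si](C)(C)OC1=C(C(O[Si](C)(C)C)=CCc2cc(Cc3ccccc3O[Si](C)(C)C)ccc2O[Si](C)(C)C)Cc2ccccc2O1 | intermediate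
12 | (2S)-6-(methylsulfanyl)-2-phenyl-2,3-dihydro-4H-pyran-4-one | CSC1=CC(=O)C[C@@H](c2ccccc2)O1 | intermediate
13 | (2S)-6-[1-[2-hydroxy-5-(2-hydroxybenzyl)phenyl]-3-oxo-3-(2-oxochroman-3-yl)propan-2-yl]-2-phenyl-2,3-dihydro-4H-pyran-4-one (side-chain CH and lactone C3 uncontrolled) | O=C1C[C@@H](c2ccccc2)OC(C(Cc2cc(Cc3ccccc3O)ccc2O)C(=O)C2Cc3ccccc3OC2=O)=C1 | intermediate
14 | isouvarinol, (2S)-5,7-dihydroxy-6-(2-hydroxybenzyl)-8-[2-hydroxy-5-(2-hydroxybenzyl)benzyl]-2-phenylchroman-4-one | O=C1C[C@@H](c2ccccc2)Oc2c(Cc3cc(Cc4ccccc4O)ccc3O)c(O)c(Cc3ccccc3O)c(O)c21 | target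

**Step count and risks**
Total step count: 7. Longest linear sequence: 5 steps (1 → 2 → 3 → 6 → 7); the second branch (4 → 5) joins at step 7.

The three steps most likely to fail are step 7, step 6 and step 5.

Step 7. A γ-substituted diene has to attack a hindered vinylogous thioester, and a crowded C4a then has to acylate. Aldol closure of C6 onto C4 could compete, and C2 could epimerise slowly during the Et3N stage. The fallback takes the C8 benzyl group out of the annulation and adds it last. It sets out from 4, 10 and 3 and comes back at 14. Hydrogenation of 4 (H2, Pd/C) gives 3-acetylchroman-2-one F1. LDA/TMSCl converts it into 2-(trimethylsilyloxy)-3-[1-(trimethylsilyloxy)vinyl]-4H-chromene F2, which has an unsubstituted diene terminus and no phenols. The same TMSOTf, then Et3N/MeOH sequence with 10 runs through (2S)-6-[2-oxo-2-(2-oxochroman-3-yl)ethyl]-2-phenyl-2,3-dihydro-4H-pyran-4-one F3 to (2S)-5,7-dihydroxy-6-(2-hydroxybenzyl)-2-phenylchroman-4-one F4. NaBH4 reduction of 3 gives 2-(hydroxymethyl)-4-(2-hydroxybenzyl)phenol F5. Its o-quinone methide (dioxane, 100 °C, cat. ZnCl2) alkylates F4 at C8, the only free A-ring carbon, to give 14.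

Step 6. Four silylations and a γ-deprotonation next to an aryl lactone may not give 11 cleanly. The fallback replaces the silyl diene by a lithium polyanion and the thioether by a sulfone. It sets out from 6 and 10 and comes back at 13. TFA in wet CH2Cl2 converts 10 into 12, which is now isolated. mCPBA oxidises it to (2S)-6-(methylsulfonyl)-2-phenyl-2,3-dihydro-4H-pyran-4-one F6. The tetralithio derivative of 6 (LDA, 4.2 equiv, THF, −78 °C) attacks F6 through its γ-carbon and expels methanesulfinate (anionic addition–elimination, β-keto-ester dianion chemistry). A buffered quench gives 13, which the Et3N/MeOH stage of step 7 closes to 14.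

Step 5. Diene 8 is untested in Ti–BINOL aldol chemistry, so the ee or the turnover may be poor. The fallback is a racemic aldol followed by enzymatic resolution. It sets out from 7 and 9 and comes back at 10. The lithium enolate of 7 (LDA, THF, −78 °C) adds to 9 to give racemic 5-hydroxy-1,1-bis(methylsulfanyl)-5-phenylpent-1-en-3-one F7. A lipase (CAL-B, vinyl acetate, MTBE) acetylates the R alcohol to (1R)-5,5-bis(methylsulfanyl)-3-oxo-1-phenylpent-4-en-1-yl acetate F8 and leaves (5S)-5-hydroxy-1,1-bis(methylsulfanyl)-5-phenylpent-1-en-3-one F9, the same sense as for 3-hydroxy-3-phenylpropanoates. TMSCl/imidazole converts F9 into 10.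

**Further compounds**
F1 | step 7 | 3-acetylchroman-2-one | CC(=O)C1Cc2ccccc2OC1=O
F2 | step 7 | 2-(trimethylsilyloxy)-3-[1-(trimethylsilyloxy)vinyl]-4H-chromene | C=C(O[Si](C)(C)C)C1=C(O[Si](C)(C)C)Oc2ccccc2C1
F3 | step 7 | (2S)-6-[2-oxo-2-(2-oxochroman-3-yl)ethyl]-2-phenyl-2,3-dihydro-4H-pyran-4-one | O=C1C[C@@H](c2ccccc2)OC(CC(=O)C2Cc3ccccc3OC2=O)=C1
F4 | step 7 | (2S)-5,7-dihydroxy-6-(2-hydroxybenzyl)-2-phenylchroman-4-one | O=C1C[C@@H](c2ccccc2)Oc2cc(O)c(Cc3ccccc3O)c(O)c21
F5 | step 7 | 2-(hydroxymethyl)-4-(2-hydroxybenzyl)phenol | OCc1cc(Cc2ccccc2O)ccc1O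
F6 | step 6 | (2S)-6-(methylsulfonyl)-2-phenyl-2,3-dihydro-4H-pyran-4-one | CS(=O)(=O)C1=CC(=O)C[C@@H](c2ccccc2)O1
F7 | step 5 | rac-5-hydroxy-1,1-bis(methylsulfanyl)-5-phenylpent-1-en-3-one | CSC(SC)=CC(=O)CC(O)c1ccccc1
F8 | step 5 | (1R)-5,5-bis(methylsulfanyl)-3-oxo-1-phenylpent-4-en-1-yl acetate | CSC(SC)=CC(=O)C[C@@H](OC(C)=O)c1ccccc1
F9 | step 5 | (5S)-5-hydroxy-1,1-bis(methylsulfanyl)-5-phenylpent-1-en-3-one | CSC(SC)=CC(=O)C[C@H](O)c1ccccc1
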